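The cycloheptane core (C1, C5–C10; seco-guaianolide numbering) holds a C9 ketone flanked by C8H2 and C10H(Me), with the oxygenated C6–C7 lactone edge β,γ to it: a masked cyclohept-3-enone, the retron of the oxy-Cope ring expansion of a cis-1,2-dialkenylcyclopropanol. Everything rests on one titanium-mediated formal (4+3) annulation: Kulinkovich cyclopropanation of a (Z)-β-alkoxy enoate (C9–C10–C1) by a 1-silyloxybutadiene (C5–C8) makes the C8–C9 bond, and in-situ oxy-Cope rearrangement of the cyclopropanolate makes the C1–C5 bond. The olefin geometries set the quaternary C1 carbinol against C5; the C6=C7 alkene left behind is then converted into the trans-fused methylene lactone.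

Key step: step 4

Remark: atoms are numbered as in a 4,5-seco-guaianolide (ring C1, C5–C10; C2–C4 and C15 = crotonoyl; C11–C13 = methylene lactone; C14 = methyl) and β is the ring face of the C5 oxygen; TADDOL = trans-2,2-dimethyl-α,α,α′,α′-tetraphenyl-1,3-dioxolane-4,5-dimethanol, taken in step 4 as whichever single enantiomer induces the (1R,2S)-cyclopropanolate.

Step 1
Reactants: 1 methyl propanoate; 2 methyl 2,2-dimethoxyacetate
Product: 3 methyl 4,4-dimethoxy-2-methyl-3-oxobutanoate (racemic)
Conditions: LiN(i-Pr)2 (LDA, 2.2 equiv), 1 (2.2 equiv), THF, −78 °C; then 2, −78 to 0 °C; aq. HCl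
Reagents that add atoms: none
Why: Crossed Claisen condensation, in which the enolate of 1 acylates the non-enolisable ester 2 and deprotonation of the β-keto ester drives the reaction; the α-stereocentre is irrelevant because it becomes sp2 in step 2.

Step 2
Reactants: 3 methyl 4,4-dimethoxy-2-methyl-3-oxobutanoate
Product: 4 methyl (2Z)-4,4-dimethoxy-3-(methoxymethoxy)-2-methylbut-2-enoate
Conditions: NaH, THF, 0 °C; then MOMCl, 0 °C to rt
Reagents that add atoms: chloromethyl methyl ether (MOMCl), COCCl
Why: O-alkylation of a β-keto ester enolate by a hard chloromethyl ether; the sodium-chelated enolate holds the enol oxygen cis to the ester and should therefore give the Z enol ether.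

Step 3
Reactants: 5 (E)-but-2-enal
Product: 6 (E)-1-(tert-butyldimethylsilyloxy)buta-1,3-diene
Conditions: TBSOTf, Et3N, Et2O, 0 °C to rt; distillation
Reagents that add atoms: tert-butyldimethylsilyl trifluoromethanesulfonate (TBSOTf), CC(C)(C)[Si](C)(C)OS(=O)(=O)C(F)(F)F
Why: Vinylogous silyl enol ether formation (O-silylation, then γ-deprotonation) gives the conjugated dienol ether, the E isomer being favoured and purified by distillation.

Step 4
Reactants: 4 methyl (2Z)-4,4-dimethoxy-3-(methoxymethoxy)-2-methylbut-2-enoate; 6 (E)-1-(tert-butyldimethylsilyloxy)buta-1,3-diene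
Product: 9 (5S,6S,7R)-5-(tert-butyldimethylsilyloxy)-6-(dimethoxymethyl)-6-(methoxymethoxy)-7-methylcyclohept-3-en-1-one, via cyclopropanolate 7 (not isolated), via titanium enolate 8 (not isolated)
Conditions: Ti(O-i-Pr)2(TADDOLate) (1.2 equiv), c-C5H9MgCl (2.5 equiv, slow addition), 6 (2 equiv), THF, 0 to 20 °C; then 45 °C; sat. aq. NH4Cl, −20 °C
Reagents that add atoms: none
Why: Divalent titanium, generated from the TADDOLate titanate and c-C5H9MgCl, exchanges cyclopentene for the monosubstituted vinyl group of 6; the titanacyclopropane inserts the ester carbonyl of 4, methoxide leaves and the β-titanio ketone closes to the cis-1,2-dialkenylcyclopropanolate 7 (Kulinkovich cyclopropanation, new C8–C9 bond), which on warming undergoes the alkoxide-accelerated [3,3] shift (oxy-Cope, boat transition state) that forms C1–C5 and the enolate 8, protonated on work-up. The closest known reaction type is the formal (4+3) annulation of alkenyl esters with 2-vinyltitanacyclopropanes through cis-dialkenylcyclopropanols, here run with a chiral TADDOLate titanate as in enantioselective Kulinkovich reactions. The cyclopropane closes by 3-exo-trig addition of the carbon–titanium bond to the ketone, and the seven-membered ring by concerted suprafacial [3,3] ring expansion across the breaking C7–C9 bond. C1 and C5 follow from the olefin geometries in the boat transition state (E-OTBS and the E-acetal carbon outside and therefore cis, Z-OMOM inside and therefore trans to C5–O), their absolute sense from the TADDOLate-controlled (1R,2S)-cyclopropanolate, and C10 from protonation of 8 anti to the pseudoaxial C1–OMOM, which also gives the more stable epimer (methyl trans to the C1 carbon substituent). The step needs chemoselective complexation of the terminal alkene of 6 (its enol ether bond and the tetrasubstituted bond of 4 are too hindered), the cis-dialkenyl relationship that the Kulinkovich closure delivers, and a Cope rate above that of β-alkoxide loss from 8, which the oxyanion acceleration and a cold quench secure.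

Step 5
Reactants: 9 cyclohept-3-enone from step 4
Product: 10 6α,7α-epoxide of 9 (oxirane anti to the C5 silyl ether)
Conditions: mCPBA, NaHCO3, CH2Cl2, 0 °C
Reagents that add atoms: 3-chloroperoxybenzoic acid (mCPBA), O=C(OO)c1cccc(Cl)c1
Why: Prilezhaev epoxidation of the only alkene, expected anti to the bulky allylic C5 silyl ether so that both epoxide C–O bonds lie on the α face; cold buffered conditions spare the ketone from Baeyer–Villiger oxidation.

Step 6
Reactants: 10 6α,7α-epoxy ketone
Product: 12 C6α-trimethylsilyloxy C7=C8 enone, via hydroxy enone 11 (not isolated)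
Conditions: Et3N, CH2Cl2, 0 °C to rt; then TMSCl, 0 °C
Reagents that add atoms: chlorotrimethylsilane (TMSCl), C[Si](C)(C)Cl
Why: E1cB opening of the β,γ-epoxy ketone (C8–H removal, C7–O cleavage) gives the γ-hydroxy enone with C6–O retained on the α face, and in-situ silylation prevents base-mediated isomerisation to a 1,4-diketone.

Step 7
Reactants: 12 C6α-trimethylsilyloxy enone; 13 ethynyltrimethylsilane
Product: 14 C7β-[(trimethylsilyl)ethynyl] ketone (C6α-OTMS, C5β-OTBS)
Conditions: 13, n-BuLi, Et2O, 0 °C; Me2AlCl; then 12, Ni(acac)2 (5 mol %), i-Bu2AlH (5 mol %), Et2O, −5 °C; aq. potassium sodium tartrate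
Reagents that add atoms: none
Why: Nickel-catalysed conjugate addition of a dimethylalkynylalane to a cyclic enone (zerovalent nickel formed from Ni(acac)2 and i-Bu2AlH); the alkynyl group enters C7 anti to the adjacent C6 silyl ether, which sets C7 trans to C6–O.

Step 8
Reactants: 14 C7β-[(trimethylsilyl)ethynyl] ketone
Product: 15 C7β-ethynyl C6α-alcohol
Conditions: K2CO3 (0.2 equiv), MeOH, 0 °C
Reagents that add atoms: none
Why: Base-catalysed methanolysis removes the alkynyl C–Si and the labile O–SiMe3 group while the hindered TBS ether, the MOM ether and the acetal persist; cold catalytic carbonate avoids β-elimination of the C1 alkoxide.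

Step 9
Reactants: 15 C7β-ethynyl C6α-alcohol
Product: 16 trans-fused α-methylene-γ-butyrolactone (C5β-OTBS, C1α-OMOM, C1β-CH(OMe)2)
Conditions: PdCl2 (5 mol %), PPh3, SnCl2, CO (8 atm), MeCN, 75 °C
Reagents that add atoms: carbon monoxide, [C-]#[O+]
Why: Palladium-catalysed cyclocarbonylation of a homopropargylic alcohol: an alkoxycarbonyl complex of divalent palladium formed from C6–OH and CO adds across the alkyne (5-exo-dig) and protonolysis releases the α-methylene lactone; no stereocentre is touched, so the trans fusion follows from steps 6 and 7.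

Step 10
Reactants: 16 protected methylene lactone
Product: 17 C5β,C1α-diol C2-aldehyde
Conditions: TFA/H2O (9:1), CH2Cl2, 0 °C to rt
Reagents that add atoms: water, O
Why: Brønsted-acid hydrolysis cleaves the TBS ether, the MOM ether and the dimethyl acetal in one operation; the α-formyl group disfavours ionisation at C1 so the tertiary carbinol should persist, and C10 remains in its more stable configuration.

Step 11
Reactants: 17 diol aldehyde; 18 (R)-2-methylbutanoic acid
Product: 19 C5 (R)-2-methylbutanoate of 17
Conditions: DCC, DMAP (cat.), CH2Cl2, 0 °C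
Reagents that add atoms: none
Why: Steglich esterification acylates the only secondary hydroxyl (C5) while the tertiary C1–OH is inert, and carbodiimide activation without a ketene pathway preserves the α-stereocentre of the acid.

Step 12
Reactants: 19 ester aldehyde; 20 (E)-1-bromoprop-1-ene
Product: 21 C2 allylic alcohols (both C2 epimers)
Conditions: CrCl2 (4 equiv), NiCl2 (1 mol %), DMF, rt
Reagents that add atoms: none
Why: Nozaki–Hiyama–Kishi coupling: the alkenyl reagent of trivalent chromium adds only to the aldehyde, tolerating the ketone, both esters and the methylene lactone, with retention of the E olefin; the new C2 stereocentre is removed in step 13.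

Step 13
Reactants: 21 C2 allylic alcohols
Product: 22 target compound CNP0153197.3
Conditions: Dess–Martin periodinane, NaHCO3, CH2Cl2, 0 °C
Reagents that add atoms: none
Why: Dess–Martin oxidation converts the secondary allylic alcohol into the E-enone; the tertiary C1–OH cannot be oxidised and buffered conditions protect the β-hydroxy ketone.

Compound list
1 | methyl propanoate | CCC(=O)OC | starting material
2 | methyl 2,2-dimethoxyacetate | COC(OC)C(=O)OC | starting material
3 | methyl 4,4-dimethoxy-2-methyl-3-oxobutanoate (racemic) | COC(OC)C(=O)C(C)C(=O)OC | intermediate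
4 | methyl (2Z)-4,4-dimethoxy-3-(methoxymethoxy)-2-methylbut-2-enoate | COC(=O)/C(C)=C(\OCOC)C(OC)OC | intermediate
5 | (E)-but-2-enal | C/C=C/C=O | starting material
6 | (E)-1-(tert-butyldimethylsilyloxy)buta-1,3-diene | C=C/C=C/O[Si](C)(C)C(C)(C)C | intermediate
7 | titanium (1R,2S)-2-[(E)-2-(tert-butyldimethylsilyloxy)ethenyl]-1-[(Z)-4,4-dimethoxy-3-(methoxymethoxy)but-2-en-2-yl]cyclopropan-1-olate (cis-dialkenyl, drawn as the alkoxide, not isolated) | [O-][C@@]1(C[C@H]1/C=C/O[Si](C)(C)C(C)(C)C)/C(C)=C(\OCOC)C(OC)OC | intermediate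
8 | titanium enolate of 9 (C9=C10 enolate, C1 and C5 as in 9, drawn as the enolate anion, not isolated) | [O-]C1=C(C)[C@@](OCOC)(C(OC)OC)[C@@H](O[Si](C)(C)C(C)(C)C)C=CC1 | intermediate
9 | (5S,6S,7R)-5-(tert-butyldimethylsilyloxy)-6-(dimethoxymethyl)-6-(methoxymethoxy)-7-methylcyclohept-3-en-1-one (C5β-OTBS, C1α-OMOM, C10α-Me) | O=C1CC=C[C@H](O[Si](C)(C)C(C)(C)C)[C@](OCOC)(C(OC)OC)[C@H]1C | intermediate
10 | 6α,7α-epoxide of 9 | O=C1C[C@H]2O[C@H]2[C@H](O[Si](C)(C)C(C)(C)C)[C@](OCOC)(C(OC)OC)[C@H]1C | intermediate
11 | C6α-hydroxy C7=C8 enone (not isolated) | O=C1C=C[C@@H](O)[C@H](O[Si](C)(C)C(C)(C)C)[C@](OCOC)(C(OC)OC)[C@H]1C | intermediate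
12 | C6α-trimethylsilyl ether of 11 | O=C1C=C[C@@H](O[Si](C)(C)C)[C@H](O[Si](C)(C)C(C)(C)C)[C@](OCOC)(C(OC)OC)[C@H]1C | intermediate
13 | ethynyltrimethylsilane | C#C[Si](C)(C)C | starting material
14 | C7β-[(trimethylsilyl)ethynyl] C9 ketone with C6α-OTMS and C5β-OTBS | O=C1C[C@H](C#C[Si](C)(C)C)[C@@H](O[Si](C)(C)C)[C@H](O[Si](C)(C)C(C)(C)C)[C@](OCOC)(C(OC)OC)[C@H]1C | intermediate
15 | C7β-ethynyl C6α-hydroxy C9 ketone | O=C1C[C@H](C#C)[C@@H](O)[C@H](O[Si](C)(C)C(C)(C)C)[C@](OCOC)(C(OC)OC)[C@H]1C | intermediate
16 | trans-fused α-methylene-γ-butyrolactone with C5β-OTBS, C1α-OMOM and C1β-dimethoxymethyl | C=C1C(=O)O[C@@H]2[C@@H]1CC(=O)[C@H](C)[C@@](OCOC)(C(OC)OC)[C@H]2O[Si](C)(C)C(C)(C)C | intermediate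
17 | C5β,C1α-dihydroxy C1β-formyl methylene lactone | C=C1C(=O)O[C@@H]2[C@@H]1CC(=O)[C@H](C)[C@@](O)(C=O)[C@H]2O | intermediate
18 | (R)-2-methylbutanoic acid | CC[C@@H](C)C(=O)O | starting material
19 | C5 (R)-2-methylbutanoate of 17 | C=C1C(=O)O[C@@H]2[C@@H]1CC(=O)[C@H](C)[C@@](O)(C=O)[C@H]2OC(=O)[C@H](C)CC | intermediate
20 | (E)-1-bromoprop-1-ene | C/C=C/Br | starting material
21 | C2 (E)-but-2-enyl carbinols, both C2 epimers | C=C1C(=O)O[C@@H]2[C@@H]1CC(=O)[C@H](C)[C@@](O)(C(O)/C=C/C)[C@H]2OC(=O)[C@H](C)CC | intermediate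
22 | CNP0153197.3 | C=C1C(=O)O[C@@H]2[C@@H]1CC(=O)[C@H](C)[C@@](O)(C(=O)/C=C/C)[C@H]2OC(=O)[C@H](C)CC | target

Total step count: 13. Longest linear sequence: 12 steps (steps 1, 2 and 4–13).

Steps most likely to fail

1. Step 4. The titanium-mediated cyclopropanation may discriminate the enantiotopic faces poorly under the TADDOLate, so that the annulation delivers material of low enantiomeric purity. The fallback sets out from 4 and 6 and returns at 9. The same one-pot cyclopropanation/oxy-Cope sequence is run with achiral ClTi(O-i-Pr)3 and c-C5H9MgCl, which gives 9 as the racemate, that is together with its antipode ent-9 F1. HF·pyridine (THF, 0 °C) cleaves the silyl ethers to (5S,6S,7R)-6-(dimethoxymethyl)-5-hydroxy-6-(methoxymethoxy)-7-methylcyclohept-3-en-1-one F2 and its antipode ent-alcohol F3. Lipase-catalysed transesterification (Burkholderia cepacia lipase, vinyl acetate, t-BuOMe, 30 °C) should acetylate the (5R)-carbinol F3 to the (5R)-acetate F4 and leave F2; this follows the empirical size model for secondary alcohols, with the quaternary C1 as the large and the vinylic C6 as the medium substituent. F2 is separated and re-silylated (TBSOTf, 2,6-lutidine, CH2Cl2, −78 °C) to give 9.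

2. Step 5. The peracid may attack the conformationally mobile cycloheptene with poor facial selectivity or syn to the C5 silyl ether. The fallback sets out from 9 and returns at 12. The 6β,7β-epoxide F5 is separated and opened with Et3N as in step 6 to the C6β-hydroxy enone F6. Mitsunobu inversion (4-nitrobenzoic acid, PPh3, DIAD, toluene, 0 °C) gives the C6α 4-nitrobenzoate F7. Methanolysis (K2CO3, MeOH, 0 °C) gives 11, which is silylated with TMSCl/Et3N to 12.

3. Step 7. The alkynylalane may add 1,2 to the ketone, the anti selectivity at C7 may erode, and the Lewis-acidic aluminium reagent may attack the acetal and silyl ethers. The fallback sets out from 12 and returns at 16, bypassing steps 8 and 9. Base-catalysed Michael addition of triethyl phosphonoacetate (t-BuOK cat., THF, 0 °C) anti to the C6 silyl ether gives the phosphonoacetate adduct F8. PPTS in MeOH (40 °C) removes the trimethylsilyl ether and closes the trans lactone to the α-(diethoxyphosphoryl) lactone F9. Horner–Wadsworth–Emmons reaction with aqueous formaldehyde (K2CO3, THF, 0 °C) installs the exocyclic methylene and gives 16.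

Further compounds
F1 | step 4 | ent-9, (5R,6R,7S)-5-(tert-butyldimethylsilyloxy)-6-(dimethoxymethyl)-6-(methoxymethoxy)-7-methylcyclohept-3-en-1-one | O=C1CC=C[C@@H](O[Si](C)(C)C(C)(C)C)[C@@](OCOC)(C(OC)OC)[C@@H]1C
F2 | step 4 | (5S,6S,7R)-6-(dimethoxymethyl)-5-hydroxy-6-(methoxymethoxy)-7-methylcyclohept-3-en-1-one | O=C1CC=C[C@H](O)[C@](OCOC)(C(OC)OC)[C@H]1C
F3 | step 4 | ent-alcohol, (5R,6R,7S)-6-(dimethoxymethyl)-5-hydroxy-6-(methoxymethoxy)-7-methylcyclohept-3-en-1-one | O=C1CC=C[C@@H](O)[C@@](OCOC)(C(OC)OC)[C@@H]1C
F4 | step 4 | (5R)-acetate of F3 | O=C1CC=C[C@@H](OC(C)=O)[C@@](OCOC)(C(OC)OC)[C@@H]1C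
F5 | step 5 | 6β,7β-epoxide of 9 (oxirane syn to the C5 silyl ether) | O=C1C[C@@H]2O[C@@H]2[C@H](O[Si](C)(C)C(C)(C)C)[C@](OCOC)(C(OC)OC)[C@H]1C
F6 | step 5 | C6β-hydroxy C7=C8 enone (C6 epimer of 11) | O=C1C=C[C@H](O)[C@H](O[Si](C)(C)C(C)(C)C)[C@](OCOC)(C(OC)OC)[C@H]1C
F7 | step 5 | C6α 4-nitrobenzoate of 11 | O=C1C=C[C@@H](OC(=O)c2ccc(cc2)[N+](=O)[O-])[C@H](O[Si](C)(C)C(C)(C)C)[C@](OCOC)(C(OC)OC)[C@H]1C
F8 | step 7 | C7β phosphonoacetate Michael adduct of 12 (C11 epimers) | O=C1C[C@H](C(C(=O)OCC)P(=O)(OCC)OCC)[C@@H](O[Si](C)(C)C)[C@H](O[Si](C)(C)C(C)(C)C)[C@](OCOC)(C(OC)OC)[C@H]1C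
F9 | step 7 | trans-fused α-(diethoxyphosphoryl)-γ-butyrolactone (C11 epimers) | CCOP(=O)(OCC)C1C(=O)O[C@@H]2[C@@H]1CC(=O)[C@H](C)[C@@](OCOC)(C(OC)OC)[C@H]2O[Si](C)(C)C(C)(C)C
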